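**Retrosynthetic overview**

- The route rests on the carbocycle C1–C5: C1 (quaternary, OMe and CO2Me), C2(OMe)=C3(OMe), the C4 ketone and C5 with its chelated cinnamoyl enol. Every ring carbon is at carbonyl level or lies between carbonyls.
- Endgame: the O–CH3 bonds at C1 and C2 are removed, leaving the cyclopentenone with free C1 and C2 hydroxyls.
- Key disconnection: ring bonds C4–C5 (Claisen), C1–C5 (aldol) and C2–C3 (Dieckmann), leading back to benzalacetone, methyl methoxyacetate and dimethyl mesoxalate in one flask. The carbocycle is the only ring and is formed here; C1 is set in the closing step.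
- Dimethyl mesoxalate comes from dimethyl malonate by oxidation.

Key step: step 2

Assumption: the sense of induction of the magnesium bis(oxazoline) controller cannot be predicted with confidence. The route is written with the ligand enantiomer that favours the (S)-ring; t-Bu-box = 2,2'-(propane-2,2-diyl)bis(4-tert-butyl-4,5-dihydro-1,3-oxazole). The configuration of the key-step product would be assigned by X-ray or ECD analysis.

Remark: enolates and alkoxides formed in the flask are treated as salts of the numbered neutral compounds. The exocyclic enol is written throughout as the hydrogen-bonded (Z)-tautomer of the target.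

**Route**

Step 1
Reactants: 1 dimethyl malonate
Product: 3 dimethyl mesoxalate (dimethyl 2-oxopropanedioate), via dimethyl dihydroxymalonate 2 (not isolated)
Conditions: NaClO2, AcOH, H2O, rt; then toluene, Dean–Stark reflux, distillation
Reagents that add atoms: sodium chlorite, [Na+].[O-]Cl=O; water, O (oxygen retained only in hydrate 2)
Why: Chlorite oxidation of the doubly activated methylene of a malonic diester is an established route to ketomalonates, which form first as the gem-diol 2 and lose water on azeotropic distillation to give the anhydrous tricarbonyl 3 (active-methylene oxidation, then dehydration of a carbonyl hydrate; no stereocentre involved).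

Step 2
Reactants: 4 benzalacetone ((E)-4-phenylbut-3-en-2-one), 5 methyl methoxyacetate, 3 dimethyl mesoxalate
Product: 8 methyl (1S,5Z)-1,2-dihydroxy-5-[(2E)-1-hydroxy-3-phenylprop-2-en-1-ylidene]-3-methoxy-4-oxocyclopent-2-ene-1-carboxylate, via styryl diketone 6 (not isolated), via hydroxymalonate adduct 7 (not isolated)
Conditions: 4, LiN(SiMe3)2 (2.1 equiv), THF, −78 °C, then 5, −78 → 0 °C; then 3 premixed with MgBr2·OEt2/t-Bu-box (1.2 equiv each; ligand enantiomer chosen for the 1S configuration) in THF, −78 → −40 °C; then LiN(i-Pr)2 (2.5 equiv), −78 → −20 °C; 1 M HCl, 0 °C
Reagents that add atoms: none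
Why: Proposed new method: the lithium enolate of 4 is acylated by 5 (crossed Claisen condensation) to the enolate of diketone 6, whose central carbon (C5) adds to the very electrophilic ketone of magnesium-bound 3 (aldol addition); proton transfer from C5 then leaves 7 as a diketonate and magnesium alkoxide that cannot revert by retro-aldol, and LiN(i-Pr)2 removes a C3 proton beside the methoxy group so that the C3 carbanion displaces methoxide from one ester on C1. The closest known reaction types are Claisen acylation of ketone enolates, aldol addition of 1,3-dicarbonyl compounds to ketomalonates and acylation of β-diketone dianions at the terminal carbon by esters; their union in one flask and the choice between two enantiotopic esters have no direct precedent. The cyclopentane ring is closed by a 5-exo-trig Dieckmann-type attack of C3 on the ester carbonyl (C2–C3 bond), pulled forward by formation of the doubly stabilised C2–C3–C4 enolate. C1 becomes stereogenic only in this closure, and its configuration is meant to be set by the twofold-symmetric bis(oxazoline) on divalent magnesium, which holds the C1 alkoxide and the ester carbonyls and leaves only one of the two esters open on the side from which the tethered C3 carbanion arrives (ligand control). The step needs C-acylation at C3 in preference to retro-aldol, O-acylation or attack at C5, which the substrate secures because C5 is already an enolate carbon, the enol lactone from O-acylation is reopened by LiOMe, and the cyclised triketone polyanion is the thermodynamic sink. On acidification the exocyclic enol of 8 should settle as the (Z)-chelate hydrogen-bonded to the C4 carbonyl.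

Step 3
Reactants: 8 methyl (1S,5Z)-1,2-dihydroxy-5-[(2E)-1-hydroxy-3-phenylprop-2-en-1-ylidene]-3-methoxy-4-oxocyclopent-2-ene-1-carboxylate
Product: 9 methyl (1S,5Z)-1-hydroxy-5-[(2E)-1-hydroxy-3-phenylprop-2-en-1-ylidene]-2,3-dimethoxy-4-oxocyclopent-2-ene-1-carboxylate
Conditions: CH2N2 (1.05 equiv), Et2O/CH2Cl2, −78 → −20 °C
Reagents that add atoms: diazomethane, C=[N+]=[N-]
Why: Diazomethane O-methylates only hydroxyls acidic enough to protonate it, and the C2 enol of 8 is a vinylogous carboxylic acid (HO–C2=C3–C4=O) far more acidic than the chelated exocyclic enol or the tertiary alcohol, while O4 is held as hydrogen-bond acceptor by the exocyclic enol, so methylation should occur at O2 and leave C1 untouched (diazomethane methylation of an acidic enol).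

Step 4
Reactants: 9 methyl (1S,5Z)-1-hydroxy-5-[(2E)-1-hydroxy-3-phenylprop-2-en-1-ylidene]-2,3-dimethoxy-4-oxocyclopent-2-ene-1-carboxylate
Product: 10 methyl (1S,5Z)-5-[(2E)-1-hydroxy-3-phenylprop-2-en-1-ylidene]-1,2,3-trimethoxy-4-oxocyclopent-2-ene-1-carboxylate (CNP0305038.1)
Conditions: LiN(SiMe3)2 (2.05 equiv), THF, −78 °C; MeOTf (1.05 equiv), −78 → −40 °C; 1 M HCl, 0 °C
Reagents that add atoms: methyl triflate, COS(=O)(=O)C(F)(F)F
Why: In the dianion the chelated lithium β-diketonate is the stabilised, weakly nucleophilic site whereas the tertiary C1 alkoxide, formed last, is the most basic oxygen and should take the hard electrophile MeOTf (Williamson-type O-methylation of the more basic site of a dianion); the alkoxide cannot fragment by retro-aldol because C5 is already an enolate carbon, so the C1 configuration is kept.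

**Compound list**

1 | dimethyl malonate | COC(=O)CC(=O)OC | starting material
2 | dimethyl 2,2-dihydroxymalonate (mesoxalate hydrate) | COC(=O)C(O)(O)C(=O)OC | intermediate
3 | dimethyl mesoxalate (dimethyl 2-oxopropanedioate) | COC(=O)C(=O)C(=O)OC | intermediate
4 | benzalacetone, (E)-4-phenylbut-3-en-2-one | CC(=O)/C=C/c1ccccc1 | starting material
5 | methyl methoxyacetate | COCC(=O)OC | starting material
6 | (E)-1-methoxy-6-phenylhex-5-ene-2,4-dione (present as its lithium enolate) | COCC(=O)CC(=O)/C=C/c1ccccc1 | intermediate
7 | dimethyl 2-hydroxy-2-[(5E)-1-methoxy-2,4-dioxo-6-phenylhex-5-en-3-yl]propanedioate (present as enolate and alkoxide) | COCC(=O)C(C(=O)/C=C/c1ccccc1)C(O)(C(=O)OC)C(=O)OC | intermediate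
8 | methyl (1S,5Z)-1,2-dihydroxy-5-[(2E)-1-hydroxy-3-phenylprop-2-en-1-ylidene]-3-methoxy-4-oxocyclopent-2-ene-1-carboxylate | COC(=O)[C@@]1(O)C(O)=C(OC)C(=O)/C1=C(O)/C=C/c1ccccc1 | intermediate
9 | methyl (1S,5Z)-1-hydroxy-5-[(2E)-1-hydroxy-3-phenylprop-2-en-1-ylidene]-2,3-dimethoxy-4-oxocyclopent-2-ene-1-carboxylate | COC(=O)[C@@]1(O)C(OC)=C(OC)C(=O)/C1=C(O)/C=C/c1ccccc1 | intermediate
10 | methyl (1S,5Z)-5-[(2E)-1-hydroxy-3-phenylprop-2-en-1-ylidene]-1,2,3-trimethoxy-4-oxocyclopent-2-ene-1-carboxylate | COC(=O)[C@@]1(OC)C(OC)=C(OC)C(=O)/C1=C(O)/C=C/c1ccccc1 | target

**Step count and risks**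

Total step count: 4. Longest linear sequence: 4 steps (1 → 3 → 8 → 9 → 10).

Steps most likely to fail:

1. Step 2 (the proposed new method). Discrimination between the two enantiotopic esters may be poor if closure on lithium outruns closure on the ligated magnesium. The cascade may also stall through retro-aldol loss of the mesoxalate unit or through O-acylation before the C3 carbanion is formed. The fallback uses known chemistry, sets out from 4, 5 and 3 and comes back at 8. Claisen condensation of 4 with 5 (LiN(SiMe3)2, THF, −78 → 0 °C) would give diketone 6, which is isolated. Amine-catalysed aldol addition of 6 to 3 (cat. Et3N, CH2Cl2, 0 °C) would give isolated adduct 7. Dianion ring closure of 7 (LiN(i-Pr)2, 3.3 equiv, THF, −78 → 0 °C, then 1 M HCl) would give the racemic triol F1. F1 would be resolved by preparative HPLC on immobilised amylose tris(3,5-dimethylphenylcarbamate) with an acidified eluent. The (S)-enantiomer 8 would be kept, its configuration assigned by comparing measured and calculated ECD spectra.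

2. Step 4. Chemoselectivity may be lost, with methylation at the diketonate oxygens or at C5 competing with the tertiary alkoxide. The fallback sets out from 9 and comes back at 10, and replaces dianion alkylation by neutral methylation of a masked diketone. BF3·OEt2 in CH2Cl2 (0 °C → rt) should tie the C4 carbonyl and the exocyclic enol into the difluoroboron chelate F2. MeOTf with 2,6-di-tert-butyl-4-methylpyridine (CH2Cl2, rt) should then methylate the only remaining hydroxyl, giving the O-methylated difluoroboron chelate F3. Mild hydrolysis (NaOAc, aqueous MeOH, 50 °C) should remove boron and free the enol of 10.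

3. Step 3. Methylation may go to O4 instead of O2, the chelated enol may be over-methylated, or diazomethane may add as a dipole to the styryl ketone. The fallback sets out from 8 and comes back at 9 (no new compound, F0). It is an acid-catalysed enol etherification under equilibrating conditions (MeOH, cat. TsOH, 3 Å molecular sieves, 40 °C). Only the vinylogous acid should etherify, and the isomer that keeps the C4 carbonyl–enol hydrogen bond, which is 9, should be the thermodynamic product.

**Further compounds**

F1 | step 2 | racemic methyl (5Z)-1,2-dihydroxy-5-[(2E)-1-hydroxy-3-phenylprop-2-en-1-ylidene]-3-methoxy-4-oxocyclopent-2-ene-1-carboxylate | COC(=O)C1(O)C(O)=C(OC)C(=O)/C1=C(O)/C=C/c1ccccc1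
F2 | step 4 | difluoroboron chelate of 9 (boron bridging the C4 oxygen and the exocyclic enol oxygen) | COC(=O)[C@@]1(O)C(OC)=C(OC)C2=[O+][B-](F)(F)OC(/C=C/c3ccccc3)=C12
F3 | step 4 | difluoroboron chelate of 10 (C1 methyl ether) | COC(=O)[C@@]1(OC)C(OC)=C(OC)C2=[O+][B-](F)(F)OC(/C=C/c3ccccc3)=C12
F0 | step 3 | none | none
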